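**Plan**

- Retrosynthesis: the O7–CH3 bond is cut first (back to the 6,7-catechol and then to its dibenzyl ether). Next, all four bonds of the pyranone ring of the 6-hydroxy-7-methoxycoumarin unit (unit A) are cut at once: C4a–C4, C8a–O1, C3–C4 and O1–C2.
- Enabling feature: in unit A the ring oxygen O1 and the CH carbon C4 sit on the neighbouring arene carbons C8a and C4a. This is the pattern left by an aryne that has taken up the oxygen and the formyl carbon of DMF. C2 and C3, with the aryloxy group already on C3, correspond to an aryloxyacetate enolate.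
- Forward: the umbelliferone ring system (unit B) is bought intact, O-alkylated to the aryloxyacetate and converted into its silyl ketene acetal. The symmetric 4,5-bis(benzyloxy)aryne precursor is made in three steps from 3,4-bis(benzyloxy)benzaldehyde.
- The only ring built in the route, the pyranone of unit A, arises in the fluoride-triggered union of aryne, DMF and ketene acetal. Debenzylation and methylation of the more acidic 7-hydroxyl finish the synthesis.
- Stereochemistry: the target has no stereocentre and no configured double bond. The ketene acetal geometry and the two transient sp3 carbons of the annulation are erased on the way.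

Key step: step 6

Assumption: 3,4-bis(benzyloxy)benzaldehyde is taken as a commercial starting material, like umbelliferone, methyl bromoacetate and DMF.

**Route**

Step 1
Reactants: 1 3,4-bis(benzyloxy)benzaldehyde
Product: 3 3,4-bis(benzyloxy)phenol, via aryl formate 2 (not isolated)
Conditions: mCPBA, CH2Cl2, 0 °C → rt; then K2CO3 (cat.), MeOH, rt
Reagents that add atoms: 3-chloroperoxybenzoic acid (mCPBA), O=C(OO)c1cccc(Cl)c1
Why: Baeyer–Villiger (Dakin-type) oxidation, in which the electron-rich aryl group migrates to give the aryl formate 2, followed by carbonate-catalysed methanolysis to the phenol; benzyl ethers are inert to both operations.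

Step 2
Reactants: 3 3,4-bis(benzyloxy)phenol
Product: 4 4,5-bis(benzyloxy)-2-bromophenol
Conditions: NBS (1.0 equiv), CH2Cl2, −20 → 0 °C
Reagents that add atoms: N-bromosuccinimide, O=C1CCC(=O)N1Br
Why: Electrophilic aromatic bromination directed by the free hydroxyl should go to the ortho position that is also para to the 3-benzyloxy group, since the other ortho position is flanked by two oxygen substituents.

Step 3
Reactants: 4 4,5-bis(benzyloxy)-2-bromophenol
Product: 8 4,5-bis(benzyloxy)-2-(trimethylsilyl)phenyl trifluoromethanesulfonate, via aryl trimethylsilyl ether 5 (not isolated), via aryllithium 6 (not isolated), via lithium 2-silylphenoxide 7 (not isolated)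
Conditions: (Me3Si)2NH, THF, 70 °C, then evaporate; n-BuLi, THF, −100 → −80 °C; Tf2O, −100 °C → rt
Reagents that add atoms: hexamethyldisilazane, C[Si](C)(C)N[Si](C)(C)C; trifluoromethanesulfonic anhydride, O=S(=O)(OS(=O)(=O)C(F)(F)F)C(F)(F)F
Why: O-silylation, bromine–lithium exchange, anionic 1,3 O→C silyl shift (retro-Brook rearrangement) and O-triflation of the resulting phenoxide form the standard passage from an ortho-bromophenol to an ortho-silylaryl triflate, and at −100 °C halogen–metal exchange should outrun any benzylic deprotonation of the benzyl ethers.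

Step 4
Reactants: 9 umbelliferone (7-hydroxy-2H-chromen-2-one); 10 methyl bromoacetate
Product: 11 methyl 2-[(2-oxo-2H-chromen-7-yl)oxy]acetate
Conditions: K2CO3, acetone, reflux
Reagents that add atoms: none
Why: Williamson ether synthesis of an acidic phenol with a reactive α-bromo ester under carbonate, conditions the lactone tolerates.

Step 5
Reactants: 11 methyl 2-[(2-oxo-2H-chromen-7-yl)oxy]acetate
Product: 13 (Z)-7-{[2-methoxy-2-(trimethylsilyloxy)ethenyl]oxy}-2H-chromen-2-one, via lithium ester enolate 12 (not isolated)
Conditions: LiN(SiMe3)2 (1.1 equiv) added to 11 and Me3SiCl (2 equiv), THF, −78 °C; evaporate, take up in dry toluene, filter from LiCl under argon, use at once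
Reagents that add atoms: chlorotrimethylsilane, C[Si](C)(C)Cl
Why: Kinetic ester enolisation with a non-nucleophilic amide under internal-quench conditions should trap the chelated lithium enolate on oxygen as the silyl ketene acetal (expected mainly Z) before it can add to the lactone of another molecule; the geometry has no consequence later.

Step 6
Reactants: 8 4,5-bis(benzyloxy)-2-(trimethylsilyl)phenyl trifluoromethanesulfonate; 13 (Z)-7-{[2-methoxy-2-(trimethylsilyloxy)ethenyl]oxy}-2H-chromen-2-one; 14 N,N-dimethylformamide
Product: 18 6,7-bis(benzyloxy)-3-[(2-oxo-2H-chromen-7-yl)oxy]-2H-chromen-2-one, via 4,5-bis(benzyloxy)benzyne 15 (not isolated), via aminomethylene ortho-quinone methide 16 (not isolated), via 4-dimethylamino dihydrocoumarin 17 (not isolated)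
Conditions: CsF (3 equiv), dry DMF (solvent), 8 and 13 (1.3 equiv) added slowly together, 25 °C; then 60 °C; aq NH4Cl work-up
Reagents that add atoms: none
Why: Fluoride removes the silyl group of 8 with loss of triflate to give the mirror-symmetric aryne 15, which adds across the C=O of solvent DMF (forming C8a–O1 and C4a–C4) to a benzoxetene that opens to the aminomethylene ortho-quinone methide 16, while fluoride also frees the ester enolate from 13. The enolate carbon adds to the iminium-like methide carbon (C3–C4), the phenoxide acylates on the ester (O1–C2) to give 17 and the expelled methoxide takes up the trimethylsilyl group, after which E1cB loss of dimethylamine installs the C3=C4 double bond. The closest known reaction type is the fluoride-induced three-component coumarin annulation of arynes, formamides and ester enolates, silyl ketene acetals or 1,3-dicarbonyl compounds, which may equally be read as a [4+2] cycloaddition of the quinone methide to the ketene acetal. The single ring formed, the pyranone of unit A, closes by 6-exo-trig attack of the phenoxide oxygen on the ester carbonyl, and no stereocentre results because the two sp3 carbons of 17 become sp2 on elimination. The step needs chemoselectivity only: the aryne must be taken by DMF and not by the enolate, which DMF as solvent and slow joint addition of 8 and 13 should secure, and the enolate must prefer the quinone methide to the lactone of unit B, which the cationic character of the methide carbon against an electron-rich 7-alkoxycoumarin should secure. Regioselectivity is no issue, since either orientation of DMF on the symmetric aryne gives the same 6,7-dioxygenated ring.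

Step 7
Reactants: 18 6,7-bis(benzyloxy)-3-[(2-oxo-2H-chromen-7-yl)oxy]-2H-chromen-2-one
Product: 20 6,7-dihydroxy-3-[(2-oxo-2H-chromen-7-yl)oxy]-2H-chromen-2-one, via cyclic chloroboronate 19 (not isolated)
Conditions: BCl3 (1 M in CH2Cl2), C6HMe5, CH2Cl2, −78 °C; then H2O, 0 °C
Reagents that add atoms: none
Why: Lewis-acid debenzylation of aryl benzyl ethers with pentamethylbenzene as benzyl-cation scavenger should leave both lactones, their C3–C4 double bonds and the C3–O aryl ether untouched, where hydrogenolysis could saturate unit B; water then hydrolyses the catechol chloroboronate 19.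

Step 8
Reactants: 20 6,7-dihydroxy-3-[(2-oxo-2H-chromen-7-yl)oxy]-2H-chromen-2-one
Product: 21 6-hydroxy-7-methoxy-3-[(2-oxo-2H-chromen-7-yl)oxy]-2H-chromen-2-one
Conditions: MeI (1.1 equiv), Li2CO3 (1.0 equiv), DMF, 40 °C, argon
Reagents that add atoms: iodomethane, CI
Why: Regioselective Williamson methylation: one equivalent of a weak base should ionise only the 7-hydroxyl, which is para to C4a and so conjugated through C4=C3 with the lactone carbonyl, as in the 4-O-selective alkylation of 3,4-dihydroxybenzaldehyde and the 7-O-alkylation of esculetin.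

**Compound list**

1 | 3,4-bis(benzyloxy)benzaldehyde | O=Cc1ccc(OCc2ccccc2)c(OCc2ccccc2)c1 | starting material
2 | 3,4-bis(benzyloxy)phenyl formate (not isolated) | O=COc1ccc(OCc2ccccc2)c(OCc2ccccc2)c1 | intermediate
3 | 3,4-bis(benzyloxy)phenol | Oc1ccc(OCc2ccccc2)c(OCc2ccccc2)c1 | intermediate
4 | 4,5-bis(benzyloxy)-2-bromophenol | Oc1cc(OCc2ccccc2)c(OCc2ccccc2)cc1Br | intermediate
5 | [4,5-bis(benzyloxy)-2-bromophenoxy]trimethylsilane (not isolated) | C[Si](C)(C)Oc1cc(OCc2ccccc2)c(OCc2ccccc2)cc1Br | intermediate
6 | {4,5-bis(benzyloxy)-2-[(trimethylsilyl)oxy]phenyl}lithium (not isolated) | [Li]c1cc(OCc2ccccc2)c(OCc2ccccc2)cc1O[Si](C)(C)C | intermediate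
7 | lithium 4,5-bis(benzyloxy)-2-(trimethylsilyl)phenolate (not isolated) | [Li+].[O-]c1cc(OCc2ccccc2)c(OCc2ccccc2)cc1[Si](C)(C)C | intermediate
8 | 4,5-bis(benzyloxy)-2-(trimethylsilyl)phenyl trifluoromethanesulfonate | C[Si](C)(C)c1cc(OCc2ccccc2)c(OCc2ccccc2)cc1OS(=O)(=O)C(F)(F)F | intermediate
9 | umbelliferone (7-hydroxy-2H-chromen-2-one) | O=c1ccc2ccc(O)cc2o1 | starting material
10 | methyl bromoacetate | COC(=O)CBr | starting material
11 | methyl 2-[(2-oxo-2H-chromen-7-yl)oxy]acetate | COC(=O)COc1ccc2ccc(=O)oc2c1 | intermediate
12 | lithium 1-methoxy-2-[(2-oxo-2H-chromen-7-yl)oxy]ethen-1-olate, O–Li cis to the aryloxy oxygen (not isolated) | CO/C([O-])=C/Oc1ccc2ccc(=O)oc2c1.[Li+] | intermediate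
13 | (Z)-7-{[2-methoxy-2-(trimethylsilyloxy)ethenyl]oxy}-2H-chromen-2-one | CO/C(O[Si](C)(C)C)=C/Oc1ccc2ccc(=O)oc2c1 | intermediate
14 | N,N-dimethylformamide | CN(C)C=O | starting material
15 | 4,5-bis(benzyloxy)benzyne (not isolated) | C1(OCc2ccccc2)=CC#CC=C1OCc1ccccc1 | intermediate
16 | 3,4-bis(benzyloxy)-6-[(dimethylamino)methylidene]cyclohexa-2,4-dien-1-one, exocyclic double-bond geometry not fixed (not isolated) | CN(C)C=C1C=C(OCc2ccccc2)C(OCc2ccccc2)=CC1=O | intermediate
17 | 6,7-bis(benzyloxy)-4-(dimethylamino)-3-[(2-oxo-2H-chromen-7-yl)oxy]-3,4-dihydro-2H-chromen-2-one, racemic mixture of diastereomers (not isolated) | CN(C)C1C(Oc2ccc3ccc(=O)oc3c2)C(=O)Oc2cc(OCc3ccccc3)c(OCc3ccccc3)cc21 | intermediate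
18 | 6,7-bis(benzyloxy)-3-[(2-oxo-2H-chromen-7-yl)oxy]-2H-chromen-2-one | O=c1oc2cc(OCc3ccccc3)c(OCc3ccccc3)cc2cc1Oc1ccc2ccc(=O)oc2c1 | intermediate
19 | 2-chloro-7-[(2-oxo-2H-chromen-7-yl)oxy]-6H-[1,3,2]dioxaborolo[4,5-g]chromen-6-one, the B-chloro cyclic boronate of catechol 20 (not isolated) | O=c1oc2cc3OB(Cl)Oc3cc2cc1Oc1ccc2ccc(=O)oc2c1 | intermediate
20 | 6,7-dihydroxy-3-[(2-oxo-2H-chromen-7-yl)oxy]-2H-chromen-2-one | Oc1cc2oc(=O)c(Oc3ccc4ccc(=O)oc4c3)cc2cc1O | intermediate
21 | 6-hydroxy-7-methoxy-3-[(2-oxo-2H-chromen-7-yl)oxy]-2H-chromen-2-one (CNP0157415.0) | COc1cc2oc(=O)c(Oc3ccc4ccc(=O)oc4c3)cc2cc1O | target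

**Step count**

Total step count: 8.
Longest linear sequence: 6 steps (steps 1, 2, 3, 6, 7 and 8, from 1).

**Steps most likely to fail**

Step 6. The enolate, a far better nucleophile than DMF, may capture the aryne itself (C-arylation or insertion into the ester), or the quinone methide may be quenched to the salicylaldehyde before the C3–C4 bond forms. The fallback builds the same ring stepwise by known chemistry and sets out from phenol 3 and ester 11. Magnesium-mediated ortho-formylation of 3 (MgCl2, Et3N, paraformaldehyde, MeCN, reflux) should give 4,5-bis(benzyloxy)-2-hydroxybenzaldehyde F1. Hydrolysis of 11 (LiOH, THF–H2O, then dilute HCl, which re-closes any opened lactone) should give 2-[(2-oxo-2H-chromen-7-yl)oxy]acetic acid F2. Perkin–Oglialoro condensation of F1 with F2 (Ac2O, Et3N, 110 °C) then forms C3–C4 and O1–C2 and returns to the route at 18.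

Step 8. Site selectivity between the two catechol hydroxyls may be poor: alkylation can run through the minor but more nucleophilic 6-phenoxide, and over-methylation to the dimethyl ether can follow. The fallback sets out from 20 and differentiates the oxygens by acyl cleavage instead of alkylation. Peracetylation (Ac2O, pyridine) should give 2-oxo-3-[(2-oxo-2H-chromen-7-yl)oxy]-2H-chromene-6,7-diyl diacetate F3. Thiolysis (PhSH, imidazole, N-methylpyrrolidone, 0 °C) removes the acetate of the more acidic phenol first and should give 7-hydroxy-2-oxo-3-[(2-oxo-2H-chromen-7-yl)oxy]-2H-chromen-6-yl acetate F4. Mitsunobu methylation of the single free hydroxyl (MeOH, PPh3, DIAD, THF), under neutral conditions that avoid acetyl migration, should give 7-methoxy-2-oxo-3-[(2-oxo-2H-chromen-7-yl)oxy]-2H-chromen-6-yl acetate F5. Methanolysis (K2CO3, MeOH) rejoins the route at 21.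

Step 5. The amide base or the lithium enolate may add to the lactone of unit B, C-silylation may compete, and the trimethylsilyl ketene acetal may hydrolyse during handling. The fallback sets out from 11 and changes the mode of enolisation: soft enolisation with t-BuMe2SiOTf and Et3N (CH2Cl2, 0 °C → rt) forms no metal enolate and uses no amide base. It should give 7-{[2-(tert-butyldimethylsilyloxy)-2-methoxyethenyl]oxy}-2H-chromen-2-one F6, a silyl ketene acetal sturdy enough for a brief aqueous wash. F6 takes the place of 13 under the conditions of step 6, and the route is rejoined at 18.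

**Further compounds**

F1 | step 6 | 4,5-bis(benzyloxy)-2-hydroxybenzaldehyde | O=Cc1cc(OCc2ccccc2)c(OCc2ccccc2)cc1O
F2 | step 6 | 2-[(2-oxo-2H-chromen-7-yl)oxy]acetic acid | OC(=O)COc1ccc2ccc(=O)oc2c1
F3 | step 8 | 2-oxo-3-[(2-oxo-2H-chromen-7-yl)oxy]-2H-chromene-6,7-diyl diacetate | CC(=O)Oc1cc2oc(=O)c(Oc3ccc4ccc(=O)oc4c3)cc2cc1OC(C)=O
F4 | step 8 | 7-hydroxy-2-oxo-3-[(2-oxo-2H-chromen-7-yl)oxy]-2H-chromen-6-yl acetate | Oc1cc2oc(=O)c(Oc3ccc4ccc(=O)oc4c3)cc2cc1OC(C)=O
F5 | step 8 | 7-methoxy-2-oxo-3-[(2-oxo-2H-chromen-7-yl)oxy]-2H-chromen-6-yl acetate | COc1cc2oc(=O)c(Oc3ccc4ccc(=O)oc4c3)cc2cc1OC(C)=O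
F6 | step 5 | 7-{[2-(tert-butyldimethylsilyloxy)-2-methoxyethenyl]oxy}-2H-chromen-2-one (mixture of geometric isomers) | COC(O[Si](C)(C)C(C)(C)C)=COc1ccc2ccc(=O)oc2c1
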